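**Retrosynthetic overview**

1. Numbering used throughout: ring C1 (tertiary carbinol carrying C7H2–O), C2 (CH–OBz), C3=C4, C5 (CH–OBz), C6 (CH–OH). The plan rests on the ring bond C1–C2: C1 is a tertiary carbinol and its neighbour C2 is oxygenated, so with C2 as a ketone this is an acyloin bond between two carbonyl carbons.
2. Endgame in reverse: O7 benzoate ⇐ free O6/O7 diol ⇐ O6/O7 acetonide carrying the O2 and O5 benzoates ⇐ C2 ketone reduced under direction of O1–H.
3. Ring formation: the cyclohexene is the only ring made. It closes at C1–C2 by a carbene-catalysed intramolecular crossed benzoin of a Z-enal (C2) onto the ketone (C1) of a 2,2-dimethyl-1,3-dioxan-5-one, whose dioxane ring is present from the first step and ends as the acetonide.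
4. The Z-enal ⇐ acetal hydrolysis and semihydrogenation ⇐ silyl ether ⇐ (S)-proline anti-aldol of the dioxanone with 4,4-diethoxybut-2-ynal, which sets C5 and C6.

Key step: step 5

**Remarks**

- Assumption: the (5aS,10bR) antipode of the triazolium salt is taken as the one whose face preference at C1 matches that of the substrate; this pairing is not derived here, and the mirror-image salt is the direct replacement if it proves mismatched.
- Species bound to a catalyst or reagent within one mechanistic event (enamine, carbene adducts, boron alkoxide) are described in the Why lines and are not numbered.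

**Route**

Step 1
Reactants: 1 2,2-dimethyl-1,3-dioxan-5-one; 2 4,4-diethoxybut-2-ynal
Product: 3 (4S)-4-[(1S)-4,4-diethoxy-1-hydroxybut-2-yn-1-yl]-2,2-dimethyl-1,3-dioxan-5-one
Conditions: (S)-proline (30 mol %), DMF, 4 °C, 2 added slowly to 1 (2 equiv)
Reagents that add atoms: none
Why: Proline-catalysed enamine aldol reaction, in which the ring-locked E-enamine of 1 adds to the Re face of the non-enolisable ynal through the carboxylic-acid-bound chair transition state, setting C6 (S) and C5 (S) anti (O5 cis to O6 in the later ring), while slow addition of 2 limits loss of the catalyst by aza-Michael addition.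

Step 2
Reactants: 3 (4S)-4-[(1S)-4,4-diethoxy-1-hydroxybut-2-yn-1-yl]-2,2-dimethyl-1,3-dioxan-5-one
Product: 4 (4S)-4-[(1S)-1-[(tert-butyldimethylsilyl)oxy]-4,4-diethoxybut-2-yn-1-yl]-2,2-dimethyl-1,3-dioxan-5-one
Conditions: TBSCl, imidazole, DMAP (cat.), DMF, rt
Reagents that add atoms: tert-butyldimethylsilyl chloride, CC(C)(C)[Si](C)(C)Cl
Why: Imidazole-promoted silyl ether formation masks O5 as a non-nucleophilic, poor leaving group for the later Z-enal, and the near-neutral conditions should leave the diethyl acetal, the acetonide and the C6 centre untouched.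

Step 3
Reactants: 4 (4S)-4-[(1S)-1-[(tert-butyldimethylsilyl)oxy]-4,4-diethoxybut-2-yn-1-yl]-2,2-dimethyl-1,3-dioxan-5-one
Product: 5 (4S)-4-[(1S,2Z)-1-[(tert-butyldimethylsilyl)oxy]-4,4-diethoxybut-2-en-1-yl]-2,2-dimethyl-1,3-dioxan-5-one
Conditions: H2 (1 atm), Pd/CaCO3 poisoned with Pb(OAc)2, quinoline, EtOAc, rt
Reagents that add atoms: none
Why: Lindlar semihydrogenation delivers H2 syn on the poisoned Pd surface and stops at the alkene, giving the Z geometry that will hold C2 near C1, while the ketone, both acetals and the silyl ether are inert.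

Step 4
Reactants: 5 (4S)-4-[(1S,2Z)-1-[(tert-butyldimethylsilyl)oxy]-4,4-diethoxybut-2-en-1-yl]-2,2-dimethyl-1,3-dioxan-5-one
Product: 6 (2Z,4S)-4-[(tert-butyldimethylsilyl)oxy]-4-[(4S)-2,2-dimethyl-5-oxo-1,3-dioxan-4-yl]but-2-enal
Conditions: TsOH·H2O (5 mol %), acetone/H2O (20:1), 0 °C, used at once
Reagents that add atoms: water, O
Why: Acid-catalysed acetal hydrolysis, in which the acyclic allylic diethyl acetal ionises far more readily than the dioxanone acetonide (deactivated by the ring ketone and held by acetone as solvent), and the cold, brief treatment should keep the Z geometry.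

Step 5
Reactants: 6 (2Z,4S)-4-[(tert-butyldimethylsilyl)oxy]-4-[(4S)-2,2-dimethyl-5-oxo-1,3-dioxan-4-yl]but-2-enal
Product: 7 (4aS,8S,8aS)-8-[(tert-butyldimethylsilyl)oxy]-4a-hydroxy-2,2-dimethyl-4a,8a-dihydro-4H-1,3-benzodioxin-5(8H)-one, the trans-fused ketol (C1 = C4a, C2 = C5 ketone, C5 = C8, C6 = C8a)
Conditions: (5aS,10bR)-2-(pentafluorophenyl)-5a,10b-dihydro-4H,6H-indeno[2,1-b][1,2,4]triazolo[4,3-d][1,4]oxazin-2-ium tetrafluoroborate (20 mol %), Et3N (20 mol %), toluene (0.02 M), 4 Å MS, 0 °C → rt, Ar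
Reagents that add atoms: none
Why: Proposed new method: the carbene adds to the aldehyde carbon C2, a proton shift gives the enaminol (Breslow intermediate, an acyl anion equivalent), this attacks the ketone carbon C1, the new alkoxide takes the enaminol proton and the triazolium leaves from C2 to restore the carbene and the C2 ketone; the closest known reaction type is the triazolium-catalysed intramolecular crossed aldehyde–ketone benzoin that gives six-membered tertiary ketols from aryl aldehydes tethered to ketones, where the arene takes the place of the Z C3=C4 bond. The cyclohexene closes 6-exo-trig at C1 with the carbonyl oxygen outside the new ring, and attack through the homoenolate carbon C4 would need a four-membered ring. The new stereocentre C1 is controlled by C6 through the dioxanone chair: with the C6–C5 bond equatorial, approach of C2 along the equatorial direction makes both new-ring bonds equatorial on the dioxane, so the bicycle is trans-fused and O1 is axial, cis to O6 and anti to H6. With the enaminol O–H gauche to O1 for proton transfer, the triazolium on C2 lies anti to O1, over the axial H6 in the trans-fused closure but over O6 and the acetonide in the cis-fused one, and the chiral aminoindanol backbone is meant to reinforce the same face. The step needs acyl-anion over homoenolate reactivity and retention of the Z geometry, which the electron-poor N-pentafluorophenyl triazolium, the weak base, the strongly electrophilic doubly alpha-oxygenated ketone and the poor leaving-group ability of the C5 silyloxy group should secure. The desired closure pays for a syn-axial O5/O1 contact in the forming half-chair, so facial selectivity at C1 is the main uncertainty.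

Step 6
Reactants: 7 (4aS,8S,8aS)-8-[(tert-butyldimethylsilyl)oxy]-4a-hydroxy-2,2-dimethyl-4a,8a-dihydro-4H-1,3-benzodioxin-5(8H)-one
Product: 8 (4aR,5S,8S,8aS)-8-[(tert-butyldimethylsilyl)oxy]-2,2-dimethyl-4a,5,8,8a-tetrahydro-4H-1,3-benzodioxine-4a,5-diol (O2 trans to O1)
Conditions: Me4NBH(OAc)3, MeCN/AcOH (1:1), −20 → 0 °C
Reagents that add atoms: none
Why: Evans–Saksena hydroxyl-directed reduction, in which exchange at the axial tertiary O1–H gives a boron-bound hydride that is delivered internally to the face of the C2 carbonyl on which O1 stands, so that H enters cis and O2 ends trans to O1 (C2 S), without 1,4-reduction of the enone.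

Step 7
Reactants: 8 (4aR,5S,8S,8aS)-8-[(tert-butyldimethylsilyl)oxy]-2,2-dimethyl-4a,5,8,8a-tetrahydro-4H-1,3-benzodioxine-4a,5-diol
Product: 9 (4aR,5S,8S,8aS)-2,2-dimethyl-4a,5,8,8a-tetrahydro-4H-1,3-benzodioxine-4a,5,8-triol
Conditions: HF·pyridine, pyridine, THF, 0 °C → rt
Reagents that add atoms: none
Why: Fluoride-mediated desilylation frees O5–H under buffered conditions that the acetonide and the allylic alcohols should tolerate, and no ester is yet present that could migrate.

Step 8
Reactants: 9 (4aR,5S,8S,8aS)-2,2-dimethyl-4a,5,8,8a-tetrahydro-4H-1,3-benzodioxine-4a,5,8-triol; 10 benzoyl chloride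
Product: 11 (4aR,5S,8S,8aS)-4a-hydroxy-2,2-dimethyl-4a,5,8,8a-tetrahydro-4H-1,3-benzodioxine-5,8-diyl dibenzoate
Conditions: BzCl (2.5 equiv), pyridine, DMAP (cat.), CH2Cl2, 0 °C → rt
Reagents that add atoms: benzoyl chloride (10), O=C(Cl)c1ccccc1
Why: DMAP-catalysed acylation esterifies the two secondary allylic hydroxyls at C2 and C5, while the tertiary O1–H is too hindered to react and, being trans to O2, cannot receive a migrating benzoyl group.

Step 9
Reactants: 11 (4aR,5S,8S,8aS)-4a-hydroxy-2,2-dimethyl-4a,5,8,8a-tetrahydro-4H-1,3-benzodioxine-5,8-diyl dibenzoate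
Product: 12 (1S,2S,5S,6S)-1,6-dihydroxy-1-(hydroxymethyl)cyclohex-3-ene-2,5-diyl dibenzoate
Conditions: AcOH/H2O (4:1), 40 °C
Reagents that add atoms: none
Why: Acid hydrolysis of the isopropylidene acetal frees O6–H and O7–H without base, so the benzoates should neither cleave nor migrate.

Step 10
Reactants: 12 (1S,2S,5S,6S)-1,6-dihydroxy-1-(hydroxymethyl)cyclohex-3-ene-2,5-diyl dibenzoate; 10 benzoyl chloride
Product: 13 [(1S,2S,5S,6S)-2,5-bis(benzoyloxy)-1,6-dihydroxycyclohex-3-en-1-yl]methyl benzoate (CNP0128482.4)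
Conditions: BzCl (1.05 equiv), pyridine, CH2Cl2, −40 → −20 °C
Reagents that add atoms: benzoyl chloride (10), O=C(Cl)c1ccccc1
Why: Rate-selective acylation, in which the primary O7–H reacts ahead of the secondary O6–H (flanked by the quaternary C1 and the C5 benzoate) and the tertiary O1–H when one equivalent of acyl chloride is used cold, leaving all four stereocentres untouched.

**Compound list**

1 | 2,2-dimethyl-1,3-dioxan-5-one | CC1(C)OCC(=O)CO1 | starting material
2 | 4,4-diethoxybut-2-ynal | CCOC(OCC)C#CC=O | starting material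
3 | (4S)-4-[(1S)-4,4-diethoxy-1-hydroxybut-2-yn-1-yl]-2,2-dimethyl-1,3-dioxan-5-one | CCOC(OCC)C#C[C@H](O)[C@@H]1OC(C)(C)OCC1=O | intermediate
4 | (4S)-4-[(1S)-1-[(tert-butyldimethylsilyl)oxy]-4,4-diethoxybut-2-yn-1-yl]-2,2-dimethyl-1,3-dioxan-5-one | CCOC(OCC)C#C[C@H](O[Si](C)(C)C(C)(C)C)[C@@H]1OC(C)(C)OCC1=O | intermediate
5 | (4S)-4-[(1S,2Z)-1-[(tert-butyldimethylsilyl)oxy]-4,4-diethoxybut-2-en-1-yl]-2,2-dimethyl-1,3-dioxan-5-one | CCOC(OCC)/C=C\[C@H](O[Si](C)(C)C(C)(C)C)[C@@H]1OC(C)(C)OCC1=O | intermediate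
6 | (2Z,4S)-4-[(tert-butyldimethylsilyl)oxy]-4-[(4S)-2,2-dimethyl-5-oxo-1,3-dioxan-4-yl]but-2-enal | O=C/C=C\[C@H](O[Si](C)(C)C(C)(C)C)[C@@H]1OC(C)(C)OCC1=O | intermediate
7 | (4aS,8S,8aS)-8-[(tert-butyldimethylsilyl)oxy]-4a-hydroxy-2,2-dimethyl-4a,8a-dihydro-4H-1,3-benzodioxin-5(8H)-one, trans-fused | O=C1C=C[C@H](O[Si](C)(C)C(C)(C)C)[C@@H]2OC(C)(C)OC[C@@]12O | intermediate
8 | (4aR,5S,8S,8aS)-8-[(tert-butyldimethylsilyl)oxy]-2,2-dimethyl-4a,5,8,8a-tetrahydro-4H-1,3-benzodioxine-4a,5-diol | CC1(C)OC[C@@]2(O)[C@@H](O)C=C[C@H](O[Si](C)(C)C(C)(C)C)[C@@H]2O1 | intermediate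
9 | (4aR,5S,8S,8aS)-2,2-dimethyl-4a,5,8,8a-tetrahydro-4H-1,3-benzodioxine-4a,5,8-triol | CC1(C)OC[C@@]2(O)[C@@H](O)C=C[C@H](O)[C@@H]2O1 | intermediate
10 | benzoyl chloride | O=C(Cl)c1ccccc1 | starting material
11 | (4aR,5S,8S,8aS)-4a-hydroxy-2,2-dimethyl-4a,5,8,8a-tetrahydro-4H-1,3-benzodioxine-5,8-diyl dibenzoate | CC1(C)OC[C@@]2(O)[C@@H](OC(=O)c3ccccc3)C=C[C@H](OC(=O)c3ccccc3)[C@@H]2O1 | intermediate
12 | (1S,2S,5S,6S)-1,6-dihydroxy-1-(hydroxymethyl)cyclohex-3-ene-2,5-diyl dibenzoate | OC[C@@]1(O)[C@@H](OC(=O)c2ccccc2)C=C[C@H](OC(=O)c2ccccc2)[C@@H]1O | intermediate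
13 | [(1S,2S,5S,6S)-2,5-bis(benzoyloxy)-1,6-dihydroxycyclohex-3-en-1-yl]methyl benzoate | O=C(OC[C@@]1(O)[C@@H](OC(=O)c2ccccc2)C=C[C@H](OC(=O)c2ccccc2)[C@@H]1O)c1ccccc1 | target

**Step count**

Total: 10 steps. Longest linear sequence: 10 steps (1 → 13; 2 enters in step 1 and 10 in steps 8 and 10).

**Steps most likely to fail**

Step 5 (the step labelled as a proposed new method). What may go wrong: the Z-enal may isomerise to the E-enal, or the carbene adduct may drain into homoenolate or redox pathways before C2 reaches C1; closure may also occur on the axial face of C1 and give the cis-fused bicycle. The fallback uses known chemistry and sets out from 4. Exhaustive hydrogenation (H2, Pd/C, EtOAc) should give the saturated acetal (4S)-4-[(1S)-1-[(tert-butyldimethylsilyl)oxy]-4,4-diethoxybutyl]-2,2-dimethyl-1,3-dioxan-5-one F1. Hydrolysis (TsOH·H2O cat., acetone/H2O) should give the keto-aldehyde (4S)-4-[(tert-butyldimethylsilyl)oxy]-4-[(4S)-2,2-dimethyl-5-oxo-1,3-dioxan-4-yl]butanal F2. The triazolium-catalysed intramolecular aldehyde–ketone benzoin, now with an ordinary aliphatic aldehyde and so within established scope, should give the saturated ketol (4aS,8S,8aS)-8-[(tert-butyldimethylsilyl)oxy]-4a-hydroxy-2,2-dimethylhexahydro-4H-1,3-benzodioxin-5-one F3. Dehydrogenation with IBX (DMSO/toluene, 70 °C), possible only toward C3 because C1 is quaternary, then installs C3=C4 and returns to the route at 7. This removes the alkene-related failure modes; the face of C1 is still governed by the dioxanone chair and the catalyst antipode.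

Step 4. What may go wrong: Z to E isomerisation of the enal under the acid that opens the acetal, or partial loss of the acetonide. The fallback reaches the aldehyde by oxidation instead of hydrolysis and sets out from 1. The (S)-proline aldol of 1 with the known aldehyde 4-[(4-methoxybenzyl)oxy]but-2-ynal should give (4S)-4-[(1S)-1-hydroxy-4-[(4-methoxybenzyl)oxy]but-2-yn-1-yl]-2,2-dimethyl-1,3-dioxan-5-one F4. Silylation (TBSCl, imidazole, DMF) should give the silyl ether F5, and semihydrogenation (H2, Pd/CaCO3 poisoned with Pb(OAc)2, quinoline) the Z-alkene F6. Removal of the 4-methoxybenzyl group (DDQ, CH2Cl2/pH 7 buffer, 0 °C) should give the Z-allylic alcohol (4S)-4-[(1S,2Z)-1-[(tert-butyldimethylsilyl)oxy]-4-hydroxybut-2-en-1-yl]-2,2-dimethyl-1,3-dioxan-5-one F7. Buffered Dess–Martin oxidation (NaHCO3, CH2Cl2, 0 °C) returns to the route at 6 without any acid.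

Step 6. What may go wrong: exchange at the hindered tertiary O1–H may be slower than undirected hydride addition, which should occur anti to the axial C1–O1 bond and give the wrong face at C2. The fallback accepts that face and corrects it by inversion; it sets out from 7. Luche reduction (NaBH4, CeCl3·7H2O, MeOH, −78 °C) should give the C2 epimer (4aR,5R,8S,8aS)-8-[(tert-butyldimethylsilyl)oxy]-2,2-dimethyl-4a,5,8,8a-tetrahydro-4H-1,3-benzodioxine-4a,5-diol F8 (O2 cis to O1). A Mitsunobu reaction with benzoic acid (PPh3, DIAD, toluene, 0 °C → rt) should invert C2 and install its benzoate in one operation, giving (4aR,5S,8S,8aS)-8-[(tert-butyldimethylsilyl)oxy]-4a-hydroxy-2,2-dimethyl-4a,5,8,8a-tetrahydro-4H-1,3-benzodioxin-5-yl benzoate F9. Desilylation (HF·pyridine, pyridine, THF) should give (4aR,5S,8S,8aS)-4a,8-dihydroxy-2,2-dimethyl-4a,5,8,8a-tetrahydro-4H-1,3-benzodioxin-5-yl benzoate F10. Benzoylation of O5–H with 10 (pyridine, DMAP cat., CH2Cl2) returns to the route at 11.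

**Further compounds**

F1 | step 5 | (4S)-4-[(1S)-1-[(tert-butyldimethylsilyl)oxy]-4,4-diethoxybutyl]-2,2-dimethyl-1,3-dioxan-5-one | CCOC(OCC)CC[C@H](O[Si](C)(C)C(C)(C)C)[C@@H]1OC(C)(C)OCC1=O
F2 | step 5 | (4S)-4-[(tert-butyldimethylsilyl)oxy]-4-[(4S)-2,2-dimethyl-5-oxo-1,3-dioxan-4-yl]butanal | O=CCC[C@H](O[Si](C)(C)C(C)(C)C)[C@@H]1OC(C)(C)OCC1=O
F3 | step 5 | (4aS,8S,8aS)-8-[(tert-butyldimethylsilyl)oxy]-4a-hydroxy-2,2-dimethylhexahydro-4H-1,3-benzodioxin-5-one | O=C1CC[C@H](O[Si](C)(C)C(C)(C)C)[C@@H]2OC(C)(C)OC[C@@]12O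
F4 | step 4 | (4S)-4-[(1S)-1-hydroxy-4-[(4-methoxybenzyl)oxy]but-2-yn-1-yl]-2,2-dimethyl-1,3-dioxan-5-one | COc1ccc(COCC#C[C@H](O)[C@@H]2OC(C)(C)OCC2=O)cc1
F5 | step 4 | (4S)-4-[(1S)-1-[(tert-butyldimethylsilyl)oxy]-4-[(4-methoxybenzyl)oxy]but-2-yn-1-yl]-2,2-dimethyl-1,3-dioxan-5-one | COc1ccc(COCC#C[C@H](O[Si](C)(C)C(C)(C)C)[C@@H]2OC(C)(C)OCC2=O)cc1
F6 | step 4 | (4S)-4-[(1S,2Z)-1-[(tert-butyldimethylsilyl)oxy]-4-[(4-methoxybenzyl)oxy]but-2-en-1-yl]-2,2-dimethyl-1,3-dioxan-5-one | COc1ccc(COC/C=C\[C@H](O[Si](C)(C)C(C)(C)C)[C@@H]2OC(C)(C)OCC2=O)cc1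
F7 | step 4 | (4S)-4-[(1S,2Z)-1-[(tert-butyldimethylsilyl)oxy]-4-hydroxybut-2-en-1-yl]-2,2-dimethyl-1,3-dioxan-5-one | OC/C=C\[C@H](O[Si](C)(C)C(C)(C)C)[C@@H]1OC(C)(C)OCC1=O
F8 | step 6 | (4aR,5R,8S,8aS)-8-[(tert-butyldimethylsilyl)oxy]-2,2-dimethyl-4a,5,8,8a-tetrahydro-4H-1,3-benzodioxine-4a,5-diol | CC1(C)OC[C@@]2(O)[C@H](O)C=C[C@H](O[Si](C)(C)C(C)(C)C)[C@@H]2O1
F9 | step 6 | (4aR,5S,8S,8aS)-8-[(tert-butyldimethylsilyl)oxy]-4a-hydroxy-2,2-dimethyl-4a,5,8,8a-tetrahydro-4H-1,3-benzodioxin-5-yl benzoate | CC1(C)OC[C@@]2(O)[C@@H](OC(=O)c3ccccc3)C=C[C@H](O[Si](C)(C)C(C)(C)C)[C@@H]2O1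
F10 | step 6 | (4aR,5S,8S,8aS)-4a,8-dihydroxy-2,2-dimethyl-4a,5,8,8a-tetrahydro-4H-1,3-benzodioxin-5-yl benzoate | CC1(C)OC[C@@]2(O)[C@@H](OC(=O)c3ccccc3)C=C[C@H](O)[C@@H]2O1
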